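**Plan**

1. After the six phenol MOM ethers are removed, one retro-[4+2] breaks C5–C6 and C3–C4 of the methylcyclohexene (C1 = C–CH3, C2 = CH=, C3 = CH–aryl, C4 = CH–aroyl, C5 = CH–aryl, C6 = CH2). This gives two isomeric C20 chalcones, a chromeno-chalcone (dienophile) and a dehydroprenyl-chalcone (diene).
2. Enabling feature: C1=C2 lies across the ring from the C4–C5 bond (cyclohexene retron). The C4 aroyl group carries the chromene 5-OH ortho to its C=O, an O,O-bidentate site that binds a chiral borate. The rival enone in the diene half is switched off by capping its own ortho-OH.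
3. Further cuts: both enone C=C bonds (Claisen-Schmidt, one shared aldehyde), the aryl–dienyl bond (Suzuki-Miyaura) and the pyran ring (prenal annulation). Both halves start from 2,4-dihydroxyacetophenone.
4. Forward order: pyran ring, the two chalcone chains, the dienyl side chain, the cyclohexene ring as the last C–C event, then sixfold unmasking.
5. Stereochemistry: all three centres arise in the cycloaddition. C4/C5 trans comes from the (E)-enone, C3/C4 cis from the (E)-diene plus endo approach, and the absolute sense (3S,4R,5S) from VANOL on boron. The end game is neither acidic nor basic, so C4 is not epimerised.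

Key step: step 9

Assumption 1: the VANOL antipode used is the one whose borate exposes the enone face leading to (3S,4R,5S). Both antipodes are commercial, so the choice can be made by trial.
Assumption 2: the axial chirality of VANOL cannot be written in SMILES, so entries that contain the ligand show constitution and carbon stereocentres only.

**Step 1**
Reactants: 1 2,4-dihydroxybenzaldehyde
Product: 2 2,4-bis(methoxymethoxy)benzaldehyde
Conditions: NaH (2.4 equiv), MOMCl (2.4 equiv), DMF, 0 °C to rt
Reagents that add atoms: chloromethyl methyl ether (MOMCl), COCCl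
Why: Williamson-type O-alkylation in which both phenoxides, including the hydrogen-bonded ortho one once NaH has deprotonated it fully, displace chloride from the very reactive chloromethyl ether, giving acetals that are inert to the hydroxide, palladium and borate steps that follow.

**Step 2**
Reactants: 3 2,4-dihydroxyacetophenone; 4 3-methylbut-2-enal (prenal)
Product: 6 1-(5-hydroxy-2,2-dimethyl-2H-chromen-6-yl)ethanone, via ortho-quinone methide 5 (not isolated)
Conditions: ethylenediammonium diacetate (10 mol %), xylenes, 140 °C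
Reagents that add atoms: none
Why: Formal [3+3] chromene annulation (Knoevenagel-type condensation, then oxa-6π electrocyclisation), in which the prenal iminium is attacked by C3, the most nucleophilic position between the two oxygens, water is lost to give 5, and the C4 oxygen closes the pyran because the 2-OH stays hydrogen-bonded to the acetyl group, so the angular 5-hydroxychromene should result.

**Step 3**
Reactants: 6 1-(5-hydroxy-2,2-dimethyl-2H-chromen-6-yl)ethanone; 2 2,4-bis(methoxymethoxy)benzaldehyde
Product: 7 (E)-3-[2,4-bis(methoxymethoxy)phenyl]-1-(5-hydroxy-2,2-dimethyl-2H-chromen-6-yl)prop-2-en-1-one (dienophile)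
Conditions: KOH, EtOH, rt; neutralised with aq NH4Cl at 0 °C
Reagents that add atoms: none
Why: Claisen-Schmidt condensation in which the methyl ketone enolate adds to the non-enolisable aldehyde and E1cB dehydration gives the favoured (E)-enone, while the phenoxide form of the ortho-OH holds back flavanone closure and the chromene and MOM groups are base-stable.

**Step 4**
Reactants: 3 2,4-dihydroxyacetophenone
Product: 8 1-(2,4-dihydroxy-3-iodophenyl)ethanone
Conditions: I2 (0.4 equiv), HIO3 (0.2 equiv), EtOH-H2O, rt
Reagents that add atoms: iodine, II; iodic acid, O=I(=O)O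
Why: Electrophilic aromatic iodination with I+ from I2/HIO3, in which C3, activated by both flanking hydroxyls, should react first under these neutral aqueous-alcoholic conditions and the exact iodine stoichiometry limits di-iodination.

**Step 5**
Reactants: 8 1-(2,4-dihydroxy-3-iodophenyl)ethanone
Product: 9 1-[3-iodo-2,4-bis(methoxymethoxy)phenyl]ethanone
Conditions: NaH (2.3 equiv), MOMCl (2.4 equiv), DMF, 0 °C to rt
Reagents that add atoms: chloromethyl methyl ether (MOMCl), COCCl
Why: Williamson-type O-alkylation in which full deprotonation breaks the OH···O=C hydrogen bond so that the hindered 2-OH is also capped, which is the device that later keeps this half from binding boron.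

**Step 6**
Reactants: 9 1-[3-iodo-2,4-bis(methoxymethoxy)phenyl]ethanone; 2 2,4-bis(methoxymethoxy)benzaldehyde
Product: 10 (E)-3-[2,4-bis(methoxymethoxy)phenyl]-1-[3-iodo-2,4-bis(methoxymethoxy)phenyl]prop-2-en-1-one
Conditions: KOH, EtOH, rt
Reagents that add atoms: none
Why: Claisen-Schmidt condensation of a fully protected methyl ketone with a non-enolisable aldehyde, giving the (E)-enone by E1cB dehydration, while the aryl iodide and the MOM ethers are inert to ethanolic hydroxide at room temperature.

**Step 7**
Reactants: 11 2-methylbut-1-en-3-yne; 12 pinacolborane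
Product: 13 (E)-4,4,5,5-tetramethyl-2-(3-methylbuta-1,3-dien-1-yl)-1,3,2-dioxaborolane
Conditions: Cp2ZrHCl (5 mol %), Et3N (10 mol %), neat, sealed tube, 40 °C
Reagents that add atoms: none
Why: Zirconocene-hydride-catalysed alkyne hydroboration, a syn and anti-Markovnikov H–B addition that is faster at the terminal alkyne than at the 1,1-disubstituted alkene and so fixes the (E)-alkenylboronate geometry.

**Step 8**
Reactants: 10 iodochalcone; 13 (E)-dienyl pinacol boronate
Product: 14 (E)-3-[2,4-bis(methoxymethoxy)phenyl]-1-{2,4-bis(methoxymethoxy)-3-[(1E)-3-methylbuta-1,3-dien-1-yl]phenyl}prop-2-en-1-one (diene)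
Conditions: Pd(OAc)2 (5 mol %), SPhos (10 mol %), K2CO3, THF-H2O, degassed, 60 °C
Reagents that add atoms: none
Why: Suzuki-Miyaura coupling in which a bulky electron-rich biarylphosphine lets Pd(0) insert into the doubly ortho-flanked C–I bond and transmetalation/reductive elimination keep the (E)-alkenyl geometry, while the enone and the MOM ethers tolerate aqueous carbonate.

**Step 9**
Reactants: 7 dienophile chalcone; 14 diene chalcone
Product: 17 hexa-MOM endo cycloadduct (3S,4R,5S), via dienophile boron chelate 15 (not isolated), via cycloadduct boron chelate 16 (not isolated)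
Conditions: VANOL (1.05 equiv, the antipode that furnishes the (3S,4R,5S) adduct), B(OPh)3 (1.0 equiv), 5 Å MS, THF, 55 °C, then volatiles off in vacuo; 7 (1.0 equiv), THF, rt; 14 (1.5 equiv), rt; aq NaHCO3 work-up; chromatography to remove any exo isomer
Reagents that add atoms: none
Why: Exchange of phenoxide on the VANOL borate for the chromene 5-OH of 7 gives the six-membered O,O-chelate 15, in which tetracoordinate boron lowers the enone LUMO and locks the C=O/C=C unit s-cis, and the electron-rich (E)-1-aryl-3-methylbutadiene of 14 then adds in a concerted but asynchronous normal-demand [4+2] cycloaddition. The closest known reaction type is the chiral biaryl-diol/boron-promoted asymmetric Diels-Alder reaction of 2'-hydroxychalcones with 1-aryl-3-methylbutadienes. One ring closes, the cyclohexene, by intermolecular suprafacial-suprafacial union that forms C6–C5 and C4–C3 and leaves the new C1=C2 alkene. C4/C5 trans is copied from the (E)-enone, C3/C4 cis follows from the (E)-diene together with the endo placement of the chelated aroyl group under the diene, and the absolute sense 3S,4R,5S comes from the vaulted phenyl-naphthyl wall of the ligand, which covers one face of the flat chelate. Regiochemistry is secured because the 1-aryl and 3-methyl groups both put the largest HOMO coefficient on the terminal CH2, which pairs with the enone β-carbon. Chemoselectivity is secured because only 7 offers a free ortho-hydroxy ketone to boron, whereas the enone of 14 is capped as its 2'-OMOM ether and twisted out of conjugation and the chromene C3=C4 bond is electron-rich and mismatched; aqueous work-up then hydrolyses 16 and returns the ligand.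

**Step 10**
Reactants: 17 hexa-MOM endo cycloadduct
Product: 19 target CNP0115975.1, via hexakis(trimethylsilyl) ether 18 (not isolated)
Conditions: TMSOTf (12 equiv), 2,2'-bipyridyl (18 equiv), MeCN-CH2Cl2, 0 °C to rt; then H2O, rt
Reagents that add atoms: none
Why: Silyl triflate/bipyridyl exchange of aromatic MOM ethers, in which the bipyridyl-buffered silyl cation activates each acetal, bipyridyl carries off the methoxymethyl cation and the aryl TMS ethers of 18 hydrolyse on addition of water, so the medium stays close to neutral and C4 is not epimerised, the C4 ketone is not ketalised by the flanking phenols, and the chromene and the 2-hydroxychalcone are left alone.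

**Compound list**

1 | 2,4-dihydroxybenzaldehyde | O=Cc1ccc(O)cc1O | starting material
2 | 2,4-bis(methoxymethoxy)benzaldehyde | O=Cc1ccc(OCOC)cc1OCOC | intermediate
3 | 2,4-dihydroxyacetophenone | CC(=O)c1ccc(O)cc1O | starting material
4 | 3-methylbut-2-enal | CC(C)=CC=O | starting material
5 | ortho-quinone methide, 4-acetyl-3-hydroxy-2-(3-methylbut-2-enylidene)cyclohexa-3,5-dien-1-one | CC(=O)C1=C(O)C(=CC=C(C)C)C(=O)C=C1 | intermediate
6 | 1-(5-hydroxy-2,2-dimethyl-2H-chromen-6-yl)ethanone | CC(=O)c1ccc2c(c1O)C=CC(C)(C)O2 | intermediate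
7 | (E)-3-[2,4-bis(methoxymethoxy)phenyl]-1-(5-hydroxy-2,2-dimethyl-2H-chromen-6-yl)prop-2-en-1-one | COCOc1ccc(/C=C/C(=O)c2ccc3c(c2O)C=CC(C)(C)O3)c(OCOC)c1 | intermediate
8 | 1-(2,4-dihydroxy-3-iodophenyl)ethanone | CC(=O)c1ccc(O)c(I)c1O | intermediate
9 | 1-[3-iodo-2,4-bis(methoxymethoxy)phenyl]ethanone | CC(=O)c1ccc(OCOC)c(I)c1OCOC | intermediate
10 | (E)-3-[2,4-bis(methoxymethoxy)phenyl]-1-[3-iodo-2,4-bis(methoxymethoxy)phenyl]prop-2-en-1-one | COCOc1ccc(/C=C/C(=O)c2ccc(OCOC)c(I)c2OCOC)c(OCOC)c1 | intermediate
11 | 2-methylbut-1-en-3-yne | C=C(C)C#C | starting material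
12 | pinacolborane | CC1(C)OBOC1(C)C | starting material
13 | (E)-4,4,5,5-tetramethyl-2-(3-methylbuta-1,3-dien-1-yl)-1,3,2-dioxaborolane | C=C(C)/C=C/B1OC(C)(C)C(C)(C)O1 | intermediate
14 | (E)-3-[2,4-bis(methoxymethoxy)phenyl]-1-{2,4-bis(methoxymethoxy)-3-[(1E)-3-methylbuta-1,3-dien-1-yl]phenyl}prop-2-en-1-one | C=C(C)/C=C/c1c(OCOC)ccc(C(=O)/C=C/c2ccc(OCOC)cc2OCOC)c1OCOC | intermediate
15 | VANOL borate O,O-chelate of 7 (boron bound to the chromene 5-O, the carbonyl O and both ligand oxygens) | COCOc1ccc(/C=C/C2=[O+][B-]3(Oc4c2ccc5OC(C)(C)C=Cc45)Oc2c(c(-c6ccccc6)cc6ccccc26)-c2c(O3)c6ccccc6cc2-c2ccccc2)c(OCOC)c1 | intermediate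
16 | VANOL borate O,O-chelate of cycloadduct 17 | CC1=C[C@H](c2c(OCOC)ccc(C(=O)/C=C/c3ccc(OCOC)cc3OCOC)c2OCOC)[C@H](C2=[O+][B-]3(Oc4c2ccc5OC(C)(C)C=Cc45)Oc2c(c(-c6ccccc6)cc6ccccc26)-c2c(O3)c6ccccc6cc2-c2ccccc2)[C@@H](c2ccc(OCOC)cc2OCOC)C1 | intermediate
17 | (E)-1-{3-[(1S,5S,6R)-5-[2,4-bis(methoxymethoxy)phenyl]-6-(5-hydroxy-2,2-dimethyl-2H-chromene-6-carbonyl)-3-methylcyclohex-2-en-1-yl]-2,4-bis(methoxymethoxy)phenyl}-3-[2,4-bis(methoxymethoxy)phenyl]prop-2-en-1-one | CC1=C[C@H](c2c(OCOC)ccc(C(=O)/C=C/c3ccc(OCOC)cc3OCOC)c2OCOC)[C@H](C(=O)c2ccc3c(c2O)C=CC(C)(C)O3)[C@@H](c2ccc(OCOC)cc2OCOC)C1 | intermediate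
18 | hexakis(trimethylsilyl) ether of the target (chromene 5-OH free) | CC1=C[C@H](c2c(O[Si](C)(C)C)ccc(C(=O)/C=C/c3ccc(O[Si](C)(C)C)cc3O[Si](C)(C)C)c2O[Si](C)(C)C)[C@H](C(=O)c2ccc3c(c2O)C=CC(C)(C)O3)[C@@H](c2ccc(O[Si](C)(C)C)cc2O[Si](C)(C)C)C1 | intermediate
19 | (E)-1-{3-[(1S,5S,6R)-5-(2,4-dihydroxyphenyl)-6-(5-hydroxy-2,2-dimethyl-2H-chromene-6-carbonyl)-3-methylcyclohex-2-en-1-yl]-2,4-dihydroxyphenyl}-3-(2,4-dihydroxyphenyl)prop-2-en-1-one | CC1=C[C@H](c2c(O)ccc(C(=O)/C=C/c3ccc(O)cc3O)c2O)[C@H](C(=O)c2ccc3c(c2O)C=CC(C)(C)O3)[C@@H](c2ccc(O)cc2O)C1 | target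

Total step count: 10
Longest linear sequence: 6 steps (4, 5, 6, 8, 9, 10)

**Steps most likely to fail**

**Step 9.**
- What may go wrong: weak endo/exo discrimination, incomplete facial shielding by the ligand, polymerisation of the diene, and boron-induced loss of the MOM group ortho to the ketone of the diene, which would switch on its own enone and open the way to oligomers.
- Fallback: it sets out from 7 and 14 and comes back at 17. The cycloaddition is run without chiral control over silica-supported silver nanoparticles (CH2Cl2, 50 °C). This heterogeneous catalyst class is known for 2'-hydroxychalcones, leans towards endo adducts, and has no Lewis acid able to touch MOM ethers.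
- It should give 17 as a racemate, that is, together with the mirror-image endo cycloadduct F1. Compound 17 is then separated by preparative chromatography on a chiral amylose-carbamate phase. Enantiopurity then rests on resolution instead of reagent control.

**Step 10.**
- What may go wrong: incomplete sixfold exchange, or acid released during the hydrolysis stage. Such acid could start ketalisation of the C4 ketone by the two flanking ortho-phenols, or addition of a phenol to the C1=C2 alkene.
- Fallback: it sets out from 7 and 10 and comes back at 19. The protecting groups are exchanged before any stereocentre exists, so that the last step becomes a mild methanolysis.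
- Dienophile half: HCl (cat.)/MeOH on 7 should give the free chromeno-chalcone triol F2. Ac2O (2.1 equiv)/pyridine at 0 °C leaves the chelated 5-OH free and gives the dienophile diacetate F3.
- Diene half: HCl (cat.)/MeOH on 10 should give the iodo-tetrahydroxychalcone F4. Ac2O/Et3N/DMAP gives the iodochalcone tetraacetate F5. Anhydrous Suzuki-Miyaura coupling with 13 (Pd(OAc)2, SPhos, CsF, dioxane, 60 °C) gives the diene tetraacetate F6.
- Union: under the conditions of step 9, F3 and F6 should pass through the diacetate boron chelate F7 and the hexaacetate adduct boron chelate F8 to the hexaacetate endo cycloadduct F9.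
- Release: K2CO3/MeOH at 0 °C releases 19.

**Step 8.**
- What may go wrong: slow oxidative addition and transmetalation at the doubly ortho-flanked iodide, with protodeboronation and polymerisation of the dienylboronate competing.
- Fallback: it sets out from 10 and comes back at 14.
- A Heck reaction of 10 with 2-methylbut-3-en-2-ol (Pd(OAc)2, Bu4NCl, NaHCO3, DMF, 70 °C) couples a robust, cheap alkene and should give the (E)-tertiary allylic alcohol F10.
- Mesylation/elimination (MsCl, Et3N, CH2Cl2, 0 °C to rt) then dehydrates F10 towards a methyl group to give 14.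

**Further compounds**

F1 | step 9 | mirror-image (3R,4S,5R) hexa-MOM endo cycloadduct | CC1=C[C@@H](c2c(OCOC)ccc(C(=O)/C=C/c3ccc(OCOC)cc3OCOC)c2OCOC)[C@@H](C(=O)c2ccc3c(c2O)C=CC(C)(C)O3)[C@H](c2ccc(OCOC)cc2OCOC)C1
F2 | step 10 | (E)-3-(2,4-dihydroxyphenyl)-1-(5-hydroxy-2,2-dimethyl-2H-chromen-6-yl)prop-2-en-1-one | O=C(/C=C/c1ccc(O)cc1O)c1ccc2c(c1O)C=CC(C)(C)O2
F3 | step 10 | (E)-3-(2,4-diacetoxyphenyl)-1-(5-hydroxy-2,2-dimethyl-2H-chromen-6-yl)prop-2-en-1-one | CC(=O)Oc1ccc(/C=C/C(=O)c2ccc3c(c2O)C=CC(C)(C)O3)c(OC(C)=O)c1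
F4 | step 10 | (E)-1-(2,4-dihydroxy-3-iodophenyl)-3-(2,4-dihydroxyphenyl)prop-2-en-1-one | O=C(/C=C/c1ccc(O)cc1O)c1ccc(O)c(I)c1O
F5 | step 10 | (E)-1-(2,4-diacetoxy-3-iodophenyl)-3-(2,4-diacetoxyphenyl)prop-2-en-1-one | CC(=O)Oc1ccc(/C=C/C(=O)c2ccc(OC(C)=O)c(I)c2OC(C)=O)c(OC(C)=O)c1
F6 | step 10 | (E)-1-{2,4-diacetoxy-3-[(1E)-3-methylbuta-1,3-dien-1-yl]phenyl}-3-(2,4-diacetoxyphenyl)prop-2-en-1-one | C=C(C)/C=C/c1c(OC(C)=O)ccc(C(=O)/C=C/c2ccc(OC(C)=O)cc2OC(C)=O)c1OC(C)=O
F7 | step 10 | VANOL borate O,O-chelate of F3 | CC(=O)Oc1ccc(/C=C/C2=[O+][B-]3(Oc4c2ccc5OC(C)(C)C=Cc45)Oc2c(c(-c6ccccc6)cc6ccccc26)-c2c(O3)c6ccccc6cc2-c2ccccc2)c(OC(C)=O)c1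
F8 | step 10 | VANOL borate O,O-chelate of F9 | CC1=C[C@H](c2c(OC(C)=O)ccc(C(=O)/C=C/c3ccc(OC(C)=O)cc3OC(C)=O)c2OC(C)=O)[C@H](C2=[O+][B-]3(Oc4c2ccc5OC(C)(C)C=Cc45)Oc2c(c(-c6ccccc6)cc6ccccc26)-c2c(O3)c6ccccc6cc2-c2ccccc2)[C@@H](c2ccc(OC(C)=O)cc2OC(C)=O)C1
F9 | step 10 | (3S,4R,5S) hexaacetate endo cycloadduct | CC1=C[C@H](c2c(OC(C)=O)ccc(C(=O)/C=C/c3ccc(OC(C)=O)cc3OC(C)=O)c2OC(C)=O)[C@H](C(=O)c2ccc3c(c2O)C=CC(C)(C)O3)[C@@H](c2ccc(OC(C)=O)cc2OC(C)=O)C1
F10 | step 8 | (E)-3-[2,4-bis(methoxymethoxy)phenyl]-1-{3-[(1E)-3-hydroxy-3-methylbut-1-en-1-yl]-2,4-bis(methoxymethoxy)phenyl}prop-2-en-1-one | CC(C)(O)/C=C/c1c(OCOC)ccc(C(=O)/C=C/c2ccc(OCOC)cc2OCOC)c1OCOC
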